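**Retrosynthetic overview**
1. Target 14 ⇐ syringyl lignan 10. In the last step the symmetric 4-hydroxy-3,5-dimethoxyphenyl ring is dearomatised, cut open (periodate → o-quinone → peracid C–C cleavage) and re-closed as the 2-pyranone-6-carboxylic acid. Either C(OH)–C(OMe) bond gives the same product.
2. 10 ⇐ aldol of (R)-β-veratrylbutyrolactone 5 with O-benzylsyringaldehyde 7, then one hydrogenolysis (benzylic OH and OBn). C3 is set trans to C4.
3. 5 ⇐ enantioselective Rh(II)-carbenoid C–H insertion of diazoacetate 4 (from alcohol 1). This sets C4.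
4. Ring order: butyrolactone first (step 2), pyranone last (step 6). The pyranone carbons are the arene carbons of syringaldehyde 6.

Assumption: the (4R)-configured Rh2(MPPIM)4 catalyst is taken to give the (R)-lactone 5 (recalled, not verified; check rotation/chiral HPLC at 5 and use the 4S catalyst if the sense is opposite), and 2 is bought.

**Step 1**
Reactants: 1 3-(3,4-dimethoxyphenyl)propan-1-ol; 2 glyoxylic acid chloride p-toluenesulfonylhydrazone
Product: 4 3-(3,4-dimethoxyphenyl)propyl 2-diazoacetate, via tosylhydrazone ester 3 (not isolated)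
Conditions: 2 (1.8 equiv), PhNMe2 (1.8 equiv), CH2Cl2, 0 °C; then Et3N (5 equiv), 0 °C → rt
Reagents that add atoms: none
Why: O-acylation of the alcohol followed by base-induced loss of sulfinate from the tosylhydrazone (House/Corey–Myers diazoacetate synthesis, a Bamford–Stevens-type elimination) gives the diazo ester under mild conditions.

**Step 2**
Reactants: 4 3-(3,4-dimethoxyphenyl)propyl 2-diazoacetate
Product: 5 (R)-4-(3,4-dimethoxybenzyl)dihydrofuran-2(3H)-one
Conditions: Rh2(4R-MPPIM)4 (1 mol %), CH2Cl2, reflux, 4 added by syringe pump over 10 h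
Reagents that add atoms: none
Why: Dirhodium-carboxamidate-catalysed intramolecular carbenoid 1,5 C–H insertion, in which the chiral ligand pocket selects one enantiotopic C2–H of the propyl chain and so sets C4 as R (about 95% ee expected, polished later by crystallisation of 10 or chiral HPLC), the five-membered transition state being preferred over β- and δ-lactone formation.

**Step 3**
Reactants: 6 syringaldehyde
Product: 7 4-(benzyloxy)-3,5-dimethoxybenzaldehyde
Conditions: BnBr (1.1 equiv), K2CO3 (1.5 equiv), DMF, 60 °C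
Reagents that add atoms: benzyl bromide, BrCc1ccccc1
Why: Williamson ether synthesis on the acidic, unhindered phenoxide masks the phenol for the enolate step.

**Step 4**
Reactants: 5 (R)-4-(3,4-dimethoxybenzyl)dihydrofuran-2(3H)-one; 7 4-(benzyloxy)-3,5-dimethoxybenzaldehyde
Product: 9 (3S,4R)-3-{[4-(benzyloxy)-3,5-dimethoxyphenyl](hydroxy)methyl}-4-(3,4-dimethoxybenzyl)dihydrofuran-2(3H)-one (3,4-trans; carbinol epimers), via lithium enolate 8 (not isolated)
Conditions: LiHMDS (1.1 equiv), THF, −78 °C, 45 min; then 7 (1.05 equiv), −78 °C, 1 h; AcOH quench at −78 °C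
Reagents that add atoms: none
Why: Lithium enolate aldol addition to a non-enolisable aldehyde, with the aldehyde approaching anti to the C4 benzyl group so that C3 is set trans (the 3S descriptor is only a CIP priority change), while the carbinol centre is irrelevant because it is removed in step 5.

**Step 5**
Reactants: 9 the aldol adduct
Product: 10 (3R,4R)-4-(3,4-dimethoxybenzyl)-3-(4-hydroxy-3,5-dimethoxybenzyl)dihydrofuran-2(3H)-one
Conditions: H2 (1–3 atm), 10% Pd/C, AcOH, HClO4 (cat.), rt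
Reagents that add atoms: none
Why: Catalytic hydrogenolysis cleaves the benzyl ether and the electron-rich (p-oxygenated) benzylic C–OH bond in one operation without touching C3 or C4, the trans lactone also being the thermodynamic isomer.

**Step 6**
Reactants: 10 (3R,4R)-4-(3,4-dimethoxybenzyl)-3-(4-hydroxy-3,5-dimethoxybenzyl)dihydrofuran-2(3H)-one
Product: 14 4-{[(3R,4R)-4-(3,4-dimethoxybenzyl)-2-oxotetrahydrofuran-3-yl]methyl}-2-oxo-2H-pyran-6-carboxylic acid (target), via o-quinone 11 (not isolated), via muconic anhydride 12 (not isolated), via methoxymuconic acid 13 (not isolated)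
Conditions: NaIO4 (1.1 equiv), MeCN/H2O 2:1, 0 °C, 15 min, extract into CH2Cl2; mCPBA (1.05 equiv), CH2Cl2, 0 °C → rt, 1 h; then THF/1 M aq. H2SO4 1:1, 50 °C
Reagents that add atoms: sodium periodate, [Na+].[O-]I(=O)(=O)=O; mCPBA, OOC(=O)c1cccc(Cl)c1; water, O
Why: Proposed new method: periodate converts the 2,6-dimethoxyphenol through its aryl periodate ester into the 3-methoxy-o-quinone 11 with loss of MeOH (the two ortho C–OMe positions are equivalent, so only one quinone can form, and the non-phenolic veratryl ring is inert), mCPBA then inserts oxygen between the two quinone carbonyls by a Baeyer–Villiger acyl shift to give anhydride 12, and aqueous acid opens 12 to the ring-derived (2E,4Z) acid 13, whose cis-disposed CO2H closes onto the enol-ether carbon with loss of MeOH to give the 2-pyranone as the thermodynamic sink without touching any stereocentre; closest known reaction types are the periodate oxidation of guaiacols and syringols to o-quinones, the peracid cleavage of o-quinones to cis,cis-muconic anhydrides and the lactonisation of 2-hydroxymuconic acids to 2-pyranone-6-carboxylic acids.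

**Compound list**
1 | 3-(3,4-dimethoxyphenyl)propan-1-ol | COc1ccc(CCCO)cc1OC | starting material
2 | glyoxylic acid chloride p-toluenesulfonylhydrazone | Cc1ccc(cc1)S(=O)(=O)NN=CC(Cl)=O | starting material
3 | 3-(3,4-dimethoxyphenyl)propyl 2-(2-tosylhydrazinylidene)acetate | COc1ccc(CCCOC(=O)C=NNS(=O)(=O)c2ccc(C)cc2)cc1OC | intermediate
4 | 3-(3,4-dimethoxyphenyl)propyl 2-diazoacetate | COc1ccc(CCCOC(=O)C=[N+]=[N-])cc1OC | intermediate
5 | (R)-4-(3,4-dimethoxybenzyl)dihydrofuran-2(3H)-one | COc1ccc(C[C@H]2COC(=O)C2)cc1OC | intermediate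
6 | syringaldehyde (4-hydroxy-3,5-dimethoxybenzaldehyde) | COc1cc(C=O)cc(OC)c1O | starting material
7 | 4-(benzyloxy)-3,5-dimethoxybenzaldehyde | COc1cc(C=O)cc(OC)c1OCc1ccccc1 | intermediate
8 | lithium (R)-4-(3,4-dimethoxybenzyl)-4,5-dihydrofuran-2-olate (enolate of 5) | [Li+].COc1ccc(C[C@H]2COC([O-])=C2)cc1OC | intermediate
9 | (3S,4R)-3-{[4-(benzyloxy)-3,5-dimethoxyphenyl](hydroxy)methyl}-4-(3,4-dimethoxybenzyl)dihydrofuran-2(3H)-one, 3,4-trans, carbinol epimers | COc1ccc(C[C@H]2COC(=O)[C@@H]2C(O)c2cc(OC)c(OCc3ccccc3)c(OC)c2)cc1OC | intermediate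
10 | (3R,4R)-4-(3,4-dimethoxybenzyl)-3-(4-hydroxy-3,5-dimethoxybenzyl)dihydrofuran-2(3H)-one | COc1ccc(C[C@H]2COC(=O)[C@@H]2Cc2cc(OC)c(O)c(OC)c2)cc1OC | intermediate
11 | (3R,4R)-4-(3,4-dimethoxybenzyl)-3-[(5-methoxy-3,4-dioxocyclohexa-1,5-dien-1-yl)methyl]dihydrofuran-2(3H)-one | COc1ccc(C[C@H]2COC(=O)[C@@H]2CC2=CC(=O)C(=O)C(OC)=C2)cc1OC | intermediate
12 | (3R,4R)-4-(3,4-dimethoxybenzyl)-3-[(3-methoxy-2,7-dioxo-2,7-dihydrooxepin-5-yl)methyl]dihydrofuran-2(3H)-one | COc1ccc(C[C@H]2COC(=O)[C@@H]2CC2=CC(=O)OC(=O)C(OC)=C2)cc1OC | intermediate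
13 | (2E,4Z)-4-{[(3R,4R)-4-(3,4-dimethoxybenzyl)-2-oxotetrahydrofuran-3-yl]methyl}-2-methoxyhexa-2,4-dienedioic acid | COc1ccc(C[C@H]2COC(=O)[C@@H]2C/C(=C/C(=O)O)/C=C(OC)\C(=O)O)cc1OC | intermediate
14 | 4-{[(3R,4R)-4-(3,4-dimethoxybenzyl)-2-oxotetrahydrofuran-3-yl]methyl}-2-oxo-2H-pyran-6-carboxylic acid | COc1ccc(C[C@H]2COC(=O)[C@@H]2Cc2cc(C(=O)O)oc(=O)c2)cc1OC | target

**Totals**
Total steps: 6. Longest linear sequence: 5 (steps 1, 2, 4, 5, 6).

**Three steps most likely to fail**

Step 6. The risks are Diels–Alder dimerisation of quinone 11, over-oxidation by the peracid, and closure of 13 to a butenolide (muconolactone type) instead of the pyranone. The fallback sets out from 10 and comes back at 14. Periodate oxidation as in step 6 but with a reductive work-up (aq. Na2S2O4) gives the isolable catechol (3R,4R)-3-(3,4-dihydroxy-5-methoxybenzyl)-4-(3,4-dimethoxybenzyl)dihydrofuran-2(3H)-one F1. Cleavage of the catechol C–C bond with Pb(OAc)4 (2.2 equiv) in MeOH/toluene at 0 °C gives dimethyl (2E,4Z)-4-{[(3R,4R)-4-(3,4-dimethoxybenzyl)-2-oxotetrahydrofuran-3-yl]methyl}-2-methoxyhexa-2,4-dienedioate F2, in which both acids are masked so that no butenolide can form. TsOH in wet dioxane at 80 °C hydrolyses the enol ether and closes the ring onto the cis ester to give methyl 4-{[(3R,4R)-4-(3,4-dimethoxybenzyl)-2-oxotetrahydrofuran-3-yl]methyl}-2-oxo-2H-pyran-6-carboxylate F3. Acidic ester hydrolysis (3 M HCl/AcOH, 70 °C) then gives 14.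

Step 5. The risks are incomplete C–OH hydrogenolysis, or dehydration to the α-benzylidene lactone followed by unselective C=C hydrogenation (cis/trans mixture at C3). The fallback sets out from 7 (together with 5) and comes back at 10, and forms the C3–CH2 bond by SN2 alkylation so that no benzylic oxygen is ever present. NaBH4 in MeOH reduces 7 to 4-(benzyloxy)-3,5-dimethoxybenzyl alcohol F4, and PBr3 in Et2O at 0 °C gives 4-(benzyloxy)-3,5-dimethoxybenzyl bromide F5. Enolate 8 (from 5, LiHMDS, THF/DMPU, −78 °C) is alkylated with F5 anti to the C4 substituent to give (3R,4R)-3-[4-(benzyloxy)-3,5-dimethoxybenzyl]-4-(3,4-dimethoxybenzyl)dihydrofuran-2(3H)-one F6. Neutral hydrogenolysis (H2, Pd/C, EtOAc) then gives 10.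

Step 2. The risks are access to the chiral catalyst, moderate yield (carbene dimers, β- or δ-lactone) and ee below the level needed. The fallback sets out from 1 and comes back at 5, with C4 set by an auxiliary instead of a catalyst. TEMPO/PhI(OAc)2 in MeCN/H2O oxidises 1 to 3-(3,4-dimethoxyphenyl)propanoic acid F7. DCC/DMAP coupling with (S)-4-benzyl-2-oxazolidinone gives (S)-4-benzyl-3-[3-(3,4-dimethoxyphenyl)propanoyl]oxazolidin-2-one F8. Evans alkylation (NaHMDS, tert-butyl bromoacetate, THF, −78 °C) gives tert-butyl (R)-4-[(S)-4-benzyl-2-oxooxazolidin-3-yl]-3-(3,4-dimethoxybenzyl)-4-oxobutanoate F9. LiBH4 (THF/MeOH, 0 °C) removes the auxiliary reductively to give tert-butyl (R)-4-(3,4-dimethoxyphenyl)-3-(hydroxymethyl)butanoate F10. TFA in CH2Cl2 then cleaves the tert-butyl ester and lactonises to 5.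

**Further compounds**
F1 | step 6 | (3R,4R)-3-(3,4-dihydroxy-5-methoxybenzyl)-4-(3,4-dimethoxybenzyl)dihydrofuran-2(3H)-one | COc1ccc(C[C@H]2COC(=O)[C@@H]2Cc2cc(O)c(O)c(OC)c2)cc1OC
F2 | step 6 | dimethyl (2E,4Z)-4-{[(3R,4R)-4-(3,4-dimethoxybenzyl)-2-oxotetrahydrofuran-3-yl]methyl}-2-methoxyhexa-2,4-dienedioate | COc1ccc(C[C@H]2COC(=O)[C@@H]2C/C(=C/C(=O)OC)/C=C(OC)\C(=O)OC)cc1OC
F3 | step 6 | methyl 4-{[(3R,4R)-4-(3,4-dimethoxybenzyl)-2-oxotetrahydrofuran-3-yl]methyl}-2-oxo-2H-pyran-6-carboxylate | COc1ccc(C[C@H]2COC(=O)[C@@H]2Cc2cc(C(=O)OC)oc(=O)c2)cc1OC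
F4 | step 5 | 4-(benzyloxy)-3,5-dimethoxybenzyl alcohol | COc1cc(CO)cc(OC)c1OCc1ccccc1
F5 | step 5 | 4-(benzyloxy)-3,5-dimethoxybenzyl bromide | COc1cc(CBr)cc(OC)c1OCc1ccccc1
F6 | step 5 | (3R,4R)-3-[4-(benzyloxy)-3,5-dimethoxybenzyl]-4-(3,4-dimethoxybenzyl)dihydrofuran-2(3H)-one | COc1ccc(C[C@H]2COC(=O)[C@@H]2Cc2cc(OC)c(OCc3ccccc3)c(OC)c2)cc1OC
F7 | step 2 | 3-(3,4-dimethoxyphenyl)propanoic acid | COc1ccc(CCC(=O)O)cc1OC
F8 | step 2 | (S)-4-benzyl-3-[3-(3,4-dimethoxyphenyl)propanoyl]oxazolidin-2-one | COc1ccc(CCC(=O)N2[C@@H](Cc3ccccc3)COC2=O)cc1OC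
F9 | step 2 | tert-butyl (R)-4-[(S)-4-benzyl-2-oxooxazolidin-3-yl]-3-(3,4-dimethoxybenzyl)-4-oxobutanoate | COc1ccc(C[C@H](CC(=O)OC(C)(C)C)C(=O)N2[C@@H](Cc3ccccc3)COC2=O)cc1OC
F10 | step 2 | tert-butyl (R)-4-(3,4-dimethoxyphenyl)-3-(hydroxymethyl)butanoate | COc1ccc(C[C@H](CC(=O)OC(C)(C)C)CO)cc1OC
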